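The target is cut at the ring B–c1 bond and at the C4–C5 and O1–C5 bonds of the butenolide. The feature exploited is that the chain from the alkyne carbon on ring B (c1) to butenolide C5, once c11 and C5 are read as an alkyne, is a twofold-symmetric 3,10-dimethyltetraenediyne. In one flask the ring B enol triflate is joined to one terminus of this diyne and (E)-2,3-dibromoacrylic acid to the other, the carboxylate closing the (Z)-ylidene butenolide. Its surviving C3 bromide then takes the ring A epoxy vinylstannane. The precursors are the hydroxy triflate, the all-E C14 diyne and the dibromo acid.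

Key step: step 17

Remark: the target is read as the (3S,5R,6S)-epoxide on ring A, the (3R)-carbinol on ring B and a (Z)-ylidene butenolide; both carbinol carbons have the same spatial configuration, so the single (4R)-enol triflate 6 feeds both rings. All polyenes are handled under argon with exclusion of light.

Step 1
Reactants: 1 4-oxoisophorone
Product: 2 (6R)-2,2,6-trimethylcyclohexane-1,4-dione
Conditions: ene-reductase (old yellow enzyme), NADP+ (cat.), glucose dehydrogenase, D-glucose, phosphate buffer pH 6.5, 30 °C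
Reagents that add atoms: none
Why: Asymmetric bioreduction of an activated alkene, in which the flavin delivers hydride to the enedione C=C and the active site protonates the neighbouring carbon from the opposite face (net trans-hydrogenation), should set the methyl-bearing carbon as 6R, while the slightly acidic buffer limits racemisation of 2 by enolisation.

Step 2
Reactants: 2 (6R)-2,2,6-trimethylcyclohexane-1,4-dione
Product: 3 (4R,6R)-4-hydroxy-2,2,6-trimethylcyclohexan-1-one
Conditions: H2 (10 bar), Raney Ni, MeOH, rt; recrystallisation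
Reagents that add atoms: none
Why: Chemoselective heterogeneous hydrogenation should reduce only the unhindered C4 ketone (C1 is flanked by a quaternary and a tertiary carbon) and deliver hydrogen to the face away from the axial C2 methyl group, so that C4 is set by substrate control as 4R with the hydroxyl trans to the C6 methyl, the minor cis alcohol being removed by crystallisation.

Step 3
Reactants: 3 (4R,6R)-4-hydroxy-2,2,6-trimethylcyclohexan-1-one
Product: 4 (4R,6R)-4-[(tert-butyldimethylsilyl)oxy]-2,2,6-trimethylcyclohexan-1-one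
Conditions: TBSCl, imidazole, DMF, rt
Reagents that add atoms: tert-butyldimethylsilyl chloride, CC(C)(C)[Si](C)(C)Cl
Why: Standard silylation of a secondary alcohol masks the hydroxyl for enolate formation and for the ring A sequence.

Step 4
Reactants: 4 (4R,6R)-4-[(tert-butyldimethylsilyl)oxy]-2,2,6-trimethylcyclohexan-1-one
Product: 6 (4R)-4-[(tert-butyldimethylsilyl)oxy]-2,6,6-trimethylcyclohex-1-en-1-yl trifluoromethanesulfonate, via lithium enolate 5 (not isolated)
Conditions: LiN(iPr)2, THF, −78 → 0 °C; PhNTf2, 0 °C → rt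
Reagents that add atoms: N-phenylbis(trifluoromethanesulfonimide), O=S(=O)(N(c1ccccc1)S(=O)(=O)C(F)(F)F)C(F)(F)F
Why: Enol triflate formation, in which the ketone can enolise only towards C6, should give a single tetrasubstituted enolate that PhNTf2 sulfonylates on oxygen; the C6 stereocentre is erased on purpose and C4 is untouched.

Step 5
Reactants: 6 (4R)-4-[(tert-butyldimethylsilyl)oxy]-2,6,6-trimethylcyclohex-1-en-1-yl trifluoromethanesulfonate
Product: 7 (4R)-4-hydroxy-2,6,6-trimethylcyclohex-1-en-1-yl trifluoromethanesulfonate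
Conditions: HF·pyridine, THF, 0 °C → rt
Reagents that add atoms: none
Why: Fluoride-driven cleavage of the silyl ether under mildly acidic conditions leaves the enol triflate intact and frees the hydroxyl of the ring B coupling partner.

Step 6
Reactants: 6 (4R)-4-[(tert-butyldimethylsilyl)oxy]-2,6,6-trimethylcyclohex-1-en-1-yl trifluoromethanesulfonate
Product: 8 methyl (4R)-4-[(tert-butyldimethylsilyl)oxy]-2,6,6-trimethylcyclohex-1-ene-1-carboxylate
Conditions: CO (1 atm), Pd(OAc)2 (5 mol %), PPh3, Et3N, MeOH/DMF, 60 °C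
Reagents that add atoms: carbon monoxide, [C-]#[O+]; methanol, CO
Why: Palladium-catalysed methoxycarbonylation of an enol triflate (oxidative addition, CO insertion, methanolysis of the acylpalladium) is an established reaction type for hindered 2,6,6-trimethylcyclohexenyl triflates.

Step 7
Reactants: 8 methyl (4R)-4-[(tert-butyldimethylsilyl)oxy]-2,6,6-trimethylcyclohex-1-ene-1-carboxylate
Product: 9 [(4R)-4-[(tert-butyldimethylsilyl)oxy]-2,6,6-trimethylcyclohex-1-en-1-yl]methanol
Conditions: iBu2AlH, CH2Cl2, −78 → 0 °C; aq. potassium sodium tartrate work-up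
Reagents that add atoms: none
Why: 1,2-Reduction of the conjugated ester by iBu2AlH gives the allylic alcohol that serves as the handle for directed epoxidation, with silyl ether and alkene inert.

Step 8
Reactants: 9 [(4R)-4-[(tert-butyldimethylsilyl)oxy]-2,6,6-trimethylcyclohex-1-en-1-yl]methanol
Product: 10 [(1R,4S,6R)-4-[(tert-butyldimethylsilyl)oxy]-2,2,6-trimethyl-7-oxabicyclo[4.1.0]heptan-1-yl]methanol
Conditions: Ti(OiPr)4, D-(−)-diethyl tartrate, tBuOOH, 4 Å molecular sieves, CH2Cl2, −20 °C
Reagents that add atoms: tert-butyl hydroperoxide, CC(C)(C)OO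
Why: In the Katsuki–Sharpless asymmetric epoxidation the titanium–D-(−)-tartrate–peroxide complex bound to the allylic alkoxide should deliver oxygen to the face of the tetrasubstituted ring alkene anti to the C4 silyloxy group, so that both epoxide carbons (C1 and C6) are set by reagent control.

Step 9
Reactants: 10 [(1R,4S,6R)-4-[(tert-butyldimethylsilyl)oxy]-2,2,6-trimethyl-7-oxabicyclo[4.1.0]heptan-1-yl]methanol
Product: 11 (1S,4S,6R)-4-[(tert-butyldimethylsilyl)oxy]-2,2,6-trimethyl-7-oxabicyclo[4.1.0]heptane-1-carbaldehyde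
Conditions: Dess–Martin periodinane, pyridine, CH2Cl2, 0 °C → rt
Reagents that add atoms: none
Why: Buffered Dess–Martin oxidation of the primary alcohol gives an aldehyde without α-hydrogen, which cannot epimerise, and keeps acid away from the epoxide.

Step 10
Reactants: 12 dibromomethane
Product: 14 (dibromomethyl)tributylstannane, via dibromomethyllithium 13 (not isolated)
Conditions: LiN(iPr)2, THF, −90 °C; Bu3SnCl, −90 °C → rt
Reagents that add atoms: tributyltin chloride, CCCC[Sn](Cl)(CCCC)CCCC
Why: Low-temperature deprotonation of dibromomethane gives the lithium carbenoid, which Bu3SnCl should trap at carbon before it decomposes (electrophilic stannylation of a carbenoid).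

Step 11
Reactants: 11 (1S,4S,6R)-4-[(tert-butyldimethylsilyl)oxy]-2,2,6-trimethyl-7-oxabicyclo[4.1.0]heptane-1-carbaldehyde; 14 (dibromomethyl)tributylstannane
Product: 15 tributyl{(E)-2-[(1S,4S,6R)-4-[(tert-butyldimethylsilyl)oxy]-2,2,6-trimethyl-7-oxabicyclo[4.1.0]heptan-1-yl]ethenyl}stannane
Conditions: CrCl2, LiI, THF/DMF, rt, dark
Reagents that add atoms: none
Why: In the Hodgson–Takai stannylolefination divalent chromium converts 14 into a geminal dichromium species that adds to the aldehyde and eliminates to the alkenylstannane, the E geometry arising from the anti arrangement of the bulky groups in the β-oxido chromium intermediate, while epoxide and silyl ether should be inert to this chemoselective reagent.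

Step 12
Reactants: 15 tributyl{(E)-2-[(1S,4S,6R)-4-[(tert-butyldimethylsilyl)oxy]-2,2,6-trimethyl-7-oxabicyclo[4.1.0]heptan-1-yl]ethenyl}stannane
Product: 16 (1R,3S,6S)-1,5,5-trimethyl-6-[(E)-2-(tributylstannyl)ethenyl]-7-oxabicyclo[4.1.0]heptan-3-ol
Conditions: Bu4NF, THF, 0 °C → rt
Reagents that add atoms: none
Why: Fluoride desilylation of the secondary TBS ether should leave vinylstannane and epoxide untouched, so the hydroxyl is freed before the final coupling.

Step 13
Reactants: 17 (E)-3-methylpent-2-en-4-yn-1-ol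
Product: 18 (E)-5-bromo-3-methylpent-3-en-1-yne
Conditions: PBr3, pyridine (cat.), Et2O, −10 °C
Reagents that add atoms: phosphorus tribromide, BrP(Br)Br
Why: Bromination of the primary allylic alcohol by PBr3 at low temperature (SN2 on the bromophosphite) should retain the E geometry of the enyne.

Step 14
Reactants: 18 (E)-5-bromo-3-methylpent-3-en-1-yne
Product: 19 [(E)-3-methylpent-2-en-4-yn-1-yl]triphenylphosphonium bromide
Conditions: PPh3, toluene, rt
Reagents that add atoms: triphenylphosphine, c1ccc(cc1)P(c1ccccc1)c1ccccc1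
Why: SN2 quaternisation of PPh3 by the primary allylic bromide gives the Wittig salt without touching the E double bond.

Step 15
Reactants: 19 [(E)-3-methylpent-2-en-4-yn-1-yl]triphenylphosphonium bromide (2.3 equiv); 20 glyoxal (40 % aqueous solution)
Product: 23 (3E,5E,7E,9E)-3,10-dimethyldodeca-3,5,7,9-tetraene-1,11-diyne, via dienynal 21 (not isolated), via E/Z isomer mixture 22 (not isolated)
Conditions: LiOEt (added slowly), EtOH, 0 °C → rt; then I2 (cat.), CH2Cl2, daylight, rt; crystallisation
Reagents that add atoms: none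
Why: Twofold Wittig olefination of glyoxal by the semistabilised allylic ylide builds the C5=C6 and C7=C8 bonds as E/Z mixtures, and iodine-catalysed isomerisation (reversible addition of iodine atoms) under mild, monitored conditions should convert the Z-disubstituted bonds into the all-E tetraene, which is purified by crystallisation.

Step 16
Reactants: 24 propiolic acid
Product: 25 (E)-2,3-dibromoacrylic acid
Conditions: Br2, CHCl3, 0 °C → rt, dark
Reagents that add atoms: bromine, BrBr
Why: Electrophilic anti addition of bromine across the triple bond, with light excluded, should give the E acid in which the β-bromide is cis to the carboxyl group.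

Step 17
Reactants: 7 (4R)-4-hydroxy-2,6,6-trimethylcyclohex-1-en-1-yl trifluoromethanesulfonate (limiting); 23 (3E,5E,7E,9E)-3,10-dimethyldodeca-3,5,7,9-tetraene-1,11-diyne (2.5 equiv); 25 (E)-2,3-dibromoacrylic acid (excess over all remaining alkyne termini)
Product: 28 (5Z)-3-bromo-5-[(2E,4E,6E,8E)-11-[(4R)-4-hydroxy-2,6,6-trimethylcyclohex-1-en-1-yl]-2,9-dimethylundeca-2,4,6,8-tetraen-10-yn-1-ylidene]furan-2(5H)-one, via terminal alkyne 26 (not isolated), via bromoenynoic acid 27 (not isolated)
Conditions: PdCl2(PPh3)2 (5 mol %), CuI (10 mol %), Et3N, degassed THF/MeCN, 7 + 23, rt → 40 °C; then 25, Et3N, rt, dark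
Reagents that add atoms: none
Why: Zerovalent palladium formed in situ inserts into the C–OTf bond of 7, the copper acetylide of one terminus of 23 transmetalates and reductive elimination gives 26, after which the same catalyst inserts into the β C–Br bond of 25, couples it with the free terminus of 26 to give carboxylate 27, and the carboxylate adds anti across the metal-activated triple bond before protodemetalation releases 28. The closest known reactions are the Sonogashira coupling of hindered 2,6,6-trimethylcyclohexenyl triflates and the tandem Sonogashira coupling–lactonisation of (Z)-3-halopropenoic acids with 1-alkynes. The butenolide closes in the 5-exo-dig mode by attack of O1 on the proximal alkyne carbon (C5), and the anti oxymetalation fixes the exocyclic C5=c11 bond as Z. No stereocentre is formed and the ring B carbinol is a spectator. Mono-coupling of the symmetric diyne is secured statistically by its excess over the limiting triflate, β-before-α bromide selectivity by the conjugate activation of the β C–Br bond and its position cis to the carboxylate, and the α-bromide of 28 should stay inert at room temperature. The diyne left over is converted by excess 25 into hydroxyl-free bromobutenolides, which are less polar than 28 and are removed by chromatography.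

Step 18
Reactants: 28 (5Z)-3-bromo-5-[(2E,4E,6E,8E)-11-[(4R)-4-hydroxy-2,6,6-trimethylcyclohex-1-en-1-yl]-2,9-dimethylundeca-2,4,6,8-tetraen-10-yn-1-ylidene]furan-2(5H)-one; 16 (1R,3S,6S)-1,5,5-trimethyl-6-[(E)-2-(tributylstannyl)ethenyl]-7-oxabicyclo[4.1.0]heptan-3-ol
Product: 29 (5Z)-3-[(E)-2-[(1S,4S,6R)-4-hydroxy-2,2,6-trimethyl-7-oxabicyclo[4.1.0]heptan-1-yl]ethenyl]-5-[(2E,4E,6E,8E)-11-[(4R)-4-hydroxy-2,6,6-trimethylcyclohex-1-en-1-yl]-2,9-dimethylundeca-2,4,6,8-tetraen-10-yn-1-ylidene]furan-2(5H)-one (target)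
Conditions: Pd2(dba)3 (5 mol %), AsPh3, degassed DMF, 40 °C, dark
Reagents that add atoms: none
Why: Stille coupling of a 3-bromobutenolide with an (E)-alkenylstannane proceeds with retention of alkene geometry, and the weakly donating AsPh3 ligand should speed transmetalation of the hindered stannane while sparing the vinyl epoxide, the (Z)-ylidene bond and both free hydroxyls.

Compound list
1 | 4-oxoisophorone (2,6,6-trimethylcyclohex-2-ene-1,4-dione) | CC1=CC(=O)CC(C)(C)C1=O | starting material
2 | (6R)-2,2,6-trimethylcyclohexane-1,4-dione | C[C@@H]1CC(=O)CC(C)(C)C1=O | intermediate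
3 | (4R,6R)-4-hydroxy-2,2,6-trimethylcyclohexan-1-one | C[C@@H]1C[C@@H](O)CC(C)(C)C1=O | intermediate
4 | (4R,6R)-4-[(tert-butyldimethylsilyl)oxy]-2,2,6-trimethylcyclohexan-1-one | C[C@@H]1C[C@@H](O[Si](C)(C)C(C)(C)C)CC(C)(C)C1=O | intermediate
5 | lithium (4R)-4-[(tert-butyldimethylsilyl)oxy]-2,6,6-trimethylcyclohex-1-en-1-olate | CC1=C(O[Li])C(C)(C)C[C@H](O[Si](C)(C)C(C)(C)C)C1 | intermediate (not isolated)
6 | (4R)-4-[(tert-butyldimethylsilyl)oxy]-2,6,6-trimethylcyclohex-1-en-1-yl trifluoromethanesulfonate | CC1=C(OS(=O)(=O)C(F)(F)F)C(C)(C)C[C@H](O[Si](C)(C)C(C)(C)C)C1 | intermediate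
7 | (4R)-4-hydroxy-2,6,6-trimethylcyclohex-1-en-1-yl trifluoromethanesulfonate | CC1=C(OS(=O)(=O)C(F)(F)F)C(C)(C)C[C@H](O)C1 | intermediate
8 | methyl (4R)-4-[(tert-butyldimethylsilyl)oxy]-2,6,6-trimethylcyclohex-1-ene-1-carboxylate | CC1=C(C(=O)OC)C(C)(C)C[C@H](O[Si](C)(C)C(C)(C)C)C1 | intermediate
9 | [(4R)-4-[(tert-butyldimethylsilyl)oxy]-2,6,6-trimethylcyclohex-1-en-1-yl]methanol | CC1=C(CO)C(C)(C)C[C@H](O[Si](C)(C)C(C)(C)C)C1 | intermediate
10 | [(1R,4S,6R)-4-[(tert-butyldimethylsilyl)oxy]-2,2,6-trimethyl-7-oxabicyclo[4.1.0]heptan-1-yl]methanol | OC[C@@]12O[C@]1(C)C[C@@H](O[Si](C)(C)C(C)(C)C)CC2(C)C | intermediate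
11 | (1S,4S,6R)-4-[(tert-butyldimethylsilyl)oxy]-2,2,6-trimethyl-7-oxabicyclo[4.1.0]heptane-1-carbaldehyde | O=C[C@@]12O[C@]1(C)C[C@@H](O[Si](C)(C)C(C)(C)C)CC2(C)C | intermediate
12 | dibromomethane | BrCBr | starting material
13 | dibromomethyllithium | [Li]C(Br)Br | intermediate (not isolated)
14 | (dibromomethyl)tributylstannane | CCCC[Sn](CCCC)(CCCC)C(Br)Br | intermediate
15 | tributyl{(E)-2-[(1S,4S,6R)-4-[(tert-butyldimethylsilyl)oxy]-2,2,6-trimethyl-7-oxabicyclo[4.1.0]heptan-1-yl]ethenyl}stannane | CCCC[Sn](CCCC)(CCCC)/C=C/[C@@]12O[C@]1(C)C[C@@H](O[Si](C)(C)C(C)(C)C)CC2(C)C | intermediate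
16 | (1R,3S,6S)-1,5,5-trimethyl-6-[(E)-2-(tributylstannyl)ethenyl]-7-oxabicyclo[4.1.0]heptan-3-ol | CCCC[Sn](CCCC)(CCCC)/C=C/[C@@]12O[C@]1(C)C[C@@H](O)CC2(C)C | intermediate
17 | (E)-3-methylpent-2-en-4-yn-1-ol | C#C/C(C)=C/CO | starting material
18 | (E)-5-bromo-3-methylpent-3-en-1-yne | C#C/C(C)=C/CBr | intermediate
19 | [(E)-3-methylpent-2-en-4-yn-1-yl]triphenylphosphonium bromide | C#C/C(C)=C/C[P+](c1ccccc1)(c1ccccc1)c1ccccc1.[Br-] | intermediate
20 | glyoxal | O=CC=O | starting material
21 | (4E)-5-methylhepta-2,4-dien-6-ynal, 2E/2Z mixture | C#C/C(C)=C/C=CC=O | intermediate (not isolated)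
22 | (3E,9E)-3,10-dimethyldodeca-3,5,7,9-tetraene-1,11-diyne, mixture of 5,7-E/Z isomers | C#C/C(C)=C/C=CC=C/C=C(C)/C#C | intermediate (not isolated)
23 | (3E,5E,7E,9E)-3,10-dimethyldodeca-3,5,7,9-tetraene-1,11-diyne | C#C/C(C)=C/C=C/C=C/C=C(C)/C#C | intermediate
24 | propiolic acid | C#CC(=O)O | starting material
25 | (E)-2,3-dibromoacrylic acid | OC(=O)/C(Br)=C\Br | intermediate
26 | (1R)-4-[(3E,5E,7E,9E)-3,10-dimethyldodeca-3,5,7,9-tetraene-1,11-diyn-1-yl]-3,5,5-trimethylcyclohex-3-en-1-ol | CC1=C(C#C/C(C)=C/C=C/C=C/C=C(C)/C#C)C(C)(C)C[C@H](O)C1 | intermediate (not isolated)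
27 | (2E,6E,8E,10E,12E)-2-bromo-15-[(4R)-4-hydroxy-2,6,6-trimethylcyclohex-1-en-1-yl]-6,13-dimethylpentadeca-2,6,8,10,12-pentaene-4,14-diynoic acid | CC1=C(C#C/C(C)=C/C=C/C=C/C=C(C)/C#C/C=C(/Br)C(=O)O)C(C)(C)C[C@H](O)C1 | intermediate (not isolated)
28 | (5Z)-3-bromo-5-[(2E,4E,6E,8E)-11-[(4R)-4-hydroxy-2,6,6-trimethylcyclohex-1-en-1-yl]-2,9-dimethylundeca-2,4,6,8-tetraen-10-yn-1-ylidene]furan-2(5H)-one | CC1=C(C#C/C(C)=C/C=C/C=C/C=C(C)/C=C2C=C(Br)C(=O)O/2)C(C)(C)C[C@H](O)C1 | intermediate
29 | (5Z)-3-[(E)-2-[(1S,4S,6R)-4-hydroxy-2,2,6-trimethyl-7-oxabicyclo[4.1.0]heptan-1-yl]ethenyl]-5-[(2E,4E,6E,8E)-11-[(4R)-4-hydroxy-2,6,6-trimethylcyclohex-1-en-1-yl]-2,9-dimethylundeca-2,4,6,8-tetraen-10-yn-1-ylidene]furan-2(5H)-one | CC1=C(C#C/C(C)=C/C=C/C=C/C=C(C)/C=C2C=C(/C=C/[C@@]34O[C@]3(C)C[C@@H](O)CC4(C)C)C(=O)O/2)C(C)(C)C[C@H](O)C1 | target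

Total step count: 18
Longest linear sequence: 11 steps (1, 2, 3, 4, 6, 7, 8, 9, 11, 12, 18)

Steps most likely to fail

Step 17. The statistical mono-coupling may be eroded by twofold coupling of the diyne or by oxidative dimerisation of its termini. The lactonisation may also leak into 6-endo closure, or the α-bromide may couple. The fallback sets out from 7 and 23 and separates the three events. The first Sonogashira coupling is run alone and the terminal alkyne 26 is isolated, with recovery of surplus 23. Compound 26 is then coupled under the same palladium–copper conditions with methyl (E)-2,3-dibromoacrylate F1, made from methyl propiolate and Br2, to give the methyl bromoenynoate F2. Mild saponification (LiOH, THF/H2O, 0 °C) gives acid 27, which is closed by AgNO3 (cat.) in acetone, the silver-catalysed 5-exo-dig lactonisation of (Z)-2-en-4-ynoic acids. The route is rejoined at 28.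

Step 15. Geometry control may be poor in the twofold olefination, glyoxal may be lost to base, and the 3E/9E geometry may erode during the iodine equilibration. The fallback sets out from 17 and 18 and builds the chain by E-selective steps only. Alcohol 17 is oxidised (MnO2, CH2Cl2) to (E)-3-methylpent-2-en-4-ynal F3. This is extended with the stabilised ylide (triphenylphosphoranylidene)acetaldehyde to (2E,4E)-5-methylhepta-2,4-dien-6-ynal F4. Bromide 18 is heated with triethyl phosphite (Arbuzov reaction) to give diethyl [(E)-3-methylpent-2-en-4-yn-1-yl]phosphonate F5. Horner–Wadsworth–Emmons olefination of F4 with the anion of F5 (NaN(SiMe3)2, THF, −78 → 0 °C) should form the C7=C8 bond E-selectively. The route is rejoined at 23.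

Step 11. Addition of the chromium carbenoid to the hindered, neopentyl-type aldehyde may be sluggish, and the epoxide may be opened by Lewis-acidic chromium salts or iodide. The fallback sets out from 11 and replaces tin by boron. Ohira–Bestmann homologation (dimethyl (1-diazo-2-oxopropyl)phosphonate, K2CO3, MeOH) gives (1R,4S,6R)-4-[(tert-butyldimethylsilyl)oxy]-1-ethynyl-2,2,6-trimethyl-7-oxabicyclo[4.1.0]heptane F6. Desilylation with Bu4NF gives (1R,3S,6R)-6-ethynyl-1,5,5-trimethyl-7-oxabicyclo[4.1.0]heptan-3-ol F7. Hydroboration with pinacolborane catalysed by Cp2Zr(H)Cl gives (1R,3S,6S)-1,5,5-trimethyl-6-[(E)-2-(4,4,5,5-tetramethyl-1,3,2-dioxaborolan-2-yl)ethenyl]-7-oxabicyclo[4.1.0]heptan-3-ol F8. Suzuki–Miyaura coupling of F8 with 28 (Pd(PPh3)4, aq. K3PO4, THF, rt) takes the place of the Stille coupling. The route is rejoined at 29.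

Further compounds
F1 | step 17 | methyl (E)-2,3-dibromoacrylate | COC(=O)/C(Br)=C\Br
F2 | step 17 | methyl (2E,6E,8E,10E,12E)-2-bromo-15-[(4R)-4-hydroxy-2,6,6-trimethylcyclohex-1-en-1-yl]-6,13-dimethylpentadeca-2,6,8,10,12-pentaene-4,14-diynoate | CC1=C(C#C/C(C)=C/C=C/C=C/C=C(C)/C#C/C=C(/Br)C(=O)OC)C(C)(C)C[C@H](O)C1
F3 | step 15 | (E)-3-methylpent-2-en-4-ynal | C#C/C(C)=C/C=O
F4 | step 15 | (2E,4E)-5-methylhepta-2,4-dien-6-ynal | C#C/C(C)=C/C=C/C=O
F5 | step 15 | diethyl [(E)-3-methylpent-2-en-4-yn-1-yl]phosphonate | C#C/C(C)=C/CP(=O)(OCC)OCC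
F6 | step 11 | (1R,4S,6R)-4-[(tert-butyldimethylsilyl)oxy]-1-ethynyl-2,2,6-trimethyl-7-oxabicyclo[4.1.0]heptane | C#C[C@@]12O[C@]1(C)C[C@@H](O[Si](C)(C)C(C)(C)C)CC2(C)C
F7 | step 11 | (1R,3S,6R)-6-ethynyl-1,5,5-trimethyl-7-oxabicyclo[4.1.0]heptan-3-ol | C#C[C@@]12O[C@]1(C)C[C@@H](O)CC2(C)C
F8 | step 11 | (1R,3S,6S)-1,5,5-trimethyl-6-[(E)-2-(4,4,5,5-tetramethyl-1,3,2-dioxaborolan-2-yl)ethenyl]-7-oxabicyclo[4.1.0]heptan-3-ol | CC1(C)OB(/C=C/[C@@]23O[C@]2(C)C[C@@H](O)CC3(C)C)OC1(C)C
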